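The runs come from a simulation from invented constants; noise was put on by code.

Counted in molar rather than in percent, a peak of target can be held against the smaller charge, the limiting reagent, since the suspect step substrate + partner -> intermediate + by-product uses one of each.

| flask | substrate | partner | remark | time |
|---|---|---|---|---|
| larch | 0.23 M | 0.069 M | run made earlier |  |
| ash | 0.23 M | 0.28 M | run made earlier |  |
| flask | 0.23 M | 0.138 M |  | 2.5 min |

| run | time / min | target / % |
|---|---|---|
| larch | 0.250 | 2.4 |
| larch | 0.333 | 6.1 |
| larch | 0.500 | 5.1 |
| larch | 0.833 | 5.1 |
| larch | 1.33 | 2.1 |
| larch | 2.00 | 0.3 |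
| larch | 3.00 | 0.1 |
| ash | 0.250 | 20.0 |
| ash | 0.333 | 22.6 |
| ash | 0.500 | 29.3 |
| ash | 0.833 | 37.8 |
| ash | 1.33 | 37.2 |
| ash | 2.00 | 32.0 |
| ash | 3.00 | 26.6 |

(each reading ± 1 percentage point)

- time up to 2.5 min at which target stands highest
- the amount of target, in percent of the substrate charged, at that time

- amounts and yields of target count crystals too
- given per volume of solution although it is solid: crystals
- on the list of suspects stand: crystals <-> target; intermediate -> side product; substrate + partner -> intermediate + by-product; intermediate <-> isomer of the product; intermediate <-> target

Two amounts matter, the peak concentration of target and the limiting charge, and we call their ratio Y. As a reading, larch, with less partner than substrate, gives 20.3 % on partner, and ash, with less substrate than partner, gives 37.8 % on substrate. The flask is charged with less partner than substrate, so there we count on partner. Our own reckoning, a straight line in limiting charge between larch and ash, gives the flask a Y of 27.8 %. That means a peak of 16.7 % of the substrate charged, at a time between the peak readings, 0.333 min in larch and 0.833 min in ash.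

The forecast gives 15 % at 0.65 min, a lower peak than ours, and says: “Whether crystals form is the main uncertainty.”

The flask gives 18.1 % at 0.935 min, with 15.0 % of the substrate charged standing as crystals, counted in target, at that time.

    crystals ⇌ target, rate k1*(cs1 - [target]) while solid is left; crystals form when [target] > cs1 (solubility = 7.10 mM, k = 7.27 /s)
    intermediate → side product (k = 0.0614 /s)
    substrate + partner → intermediate + by-product (k = 0.215 /M/s)
    intermediate ⇌ isomer of the product (K = 2.58, k = 0.00141 /s)
    intermediate ⇌ target (K = 0.640, k = 0.101 /s)

The flask's Y is 30.2 %, above our 27.8 %. A neighbouring flask has the same partner charge but 0.58 M of substrate, and there partner is the limiting reagent, with 0 % of it left at 2.50 min. Our Y predicts 6.62 % of its substrate, while that flask reaches 10.5 %, a Y of 44.2 %.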